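The readings come from a simulation with constants of no real substance.

| setting | birch | north | east |
|---|---|---|---|
| starting material | 0.50 M | 0.12 M | 0.50 M |
| coupling partner | 0.75 M | 1.50 M | 0.750 M |
| protic impurity | 0.10 M | 0.100 M | 0.100 M |
| catalyst | 1.7 mM | 2.5 mM | 2.5 mM |
| temperature | 35 °C |  |  |
| remark | run made earlier | at 35 °C throughout | at 35 °C until 40 s, from then on at −5 °C |
| time |  | 3.0 min | 3.0 min |
birch run (percent of the starting material charged): time / s: product / % = 10.0: 14.9; 12.0: 16.8; 20.0: 24.1; 25.0: 26.8; 40.0: 36.2; 60.0: 44.8

(each reading ± 0.5 percentage points)
- a reading or a percentage of product counts all its forms, free or not
- the earlier runs do not show what temperature does; that part of a forecast is a guess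
- no earlier run changes the charge of catalyst; that part of a forecast is a guess
* which one finishes higher in amount of product, in percent of the starting material charged ("neither" within 2 percentage points) (north / east / neither)
* amount of product at the end, in percent of the starting material charged, north
* amount of product at the end, in percent of the starting material charged, east

- Starting material that protic impurity has taken cannot also become product. That the two react one for one is our guess, since no earlier run varies the impurity.
- North's ratio of protic impurity to starting material is 0.833; we call this ratio, the equivalents of impurity, the claim. The two amounts in it are the ones we reckon with.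
- Partner is not a third amount: north holds 1.50 M against 0.12 M of starting material, so starting material is the limiting reagent.
- Time is not one either. Birch's last reading, scaled in proportion to north's partner and catalyst (a guess), makes north's time 5.24 lifetimes of starting material.
- So we solve the two ends. If the impurity is much the quicker of the two reactions, north keeps 16.7% of its starting material for product; if much the slower, it keeps all of it. No earlier run varies the impurity, so we take the middle, 58.3%.
- East's claim is 0.200, but it has 40 s warm. Birch's reading at that time, scaled for catalyst (a guess), gives east 48.4% of product at the change of temperature, and what the cold adds is a guess. We put north higher.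
- The forecast says north, with north at 96% (82% to 100%) and east at 48% (42% to 57%), holding that “the excess partner can only help”.
- North ends at 66.5% and east at 50.7%, so north finishes higher.

    starting material + protic impurity → quenched substrate (k = 0.320 M⁻¹ s⁻¹, Ea = 41.0 kJ mol⁻¹)
    coupling partner ⇌ dormant form (K = 0.550, k = 0.0520 s⁻¹, Ea = 82.0 kJ mol⁻¹, ΔH = −54.0 kJ mol⁻¹)
    starting material + coupling partner + catalyst → catalyst + product (k = 18.0 M⁻² s⁻¹, Ea = 41.0 kJ mol⁻¹)
    crystals ⇌ product, rate k4*(cs4 - [product]) while solid is left; crystals form when [product] > cs4 (solubility = 18.0 mM, k = 0.740 s⁻¹)
    (constants at 35 °C)

- North spent 40.1% of its impurity, which at its claim is 33.5% of its starting material, and with 0% of starting material left north stands at 66.5%, above our middle. The neighbour is north with 0.025 M of impurity, so its claim is 0.208, its lower end 79.2% and its middle 89.6%. The neighbour spent 51.3% of its impurity, which at its claim is 10.7% of its starting material, and it ends at 89.3%.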